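Locants: plain numbers and rings A, C, B refer to the flavone. Doubly primed numbers refer to the flavanone.

**Plan**
- Cuts, latest first: the four O-benzyl bonds; the aryl–C2'' bond; the second pyranone at O1''–C2'' and C2''–C3''; the acetyl–C4a'' bond; flavone ring C at C2–C3 and O1–C2; and the ring A–C4 bond of a deoxybenzoin.
- Enabling feature: flavone C2=C3 is a tetrasubstituted enol-ether alkene with an aryl group on each carbon. C3 lies between the C4 ketone and flavanone C6''. With ring C opened, C3 is the acidic CH2 of a 2-hydroxydeoxybenzoin, and the crowded C3–C6'' bond is just the aryl–CH2 bond of an arylacetaldehyde.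
- Forward order: the ring A aryllithium is joined to the arylacetaldehyde to give the deoxybenzoin. Ring C is then closed with anisoyl chloride, the pendant ring is acetylated through its aryl iodide, a second chromone is closed, and that chromone is converted to the flavanone.
- Stereochemistry: the only stereocentre, C2'', is (R) by CIP analysis of the given SMILES. A rhodium/(R)-bisphosphine-catalysed 1,4-addition of the arylboronic acid sets it, and neutral hydrogenolysis preserves it.

Key step: step 9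

Assumption: the C3–C6'' aryl–aryl axis has no descriptor in the target, so rotamers or slowly interconverting atropisomers from compound 19 onward are carried together and counted as one compound.

**Step 1**
Reactants: 1 5-methoxyresorcinol
Product: 2 1-methoxy-3,5-bis(methoxymethoxy)benzene
Conditions: NaH (2.4 equiv), MOMCl (2.4 equiv), DMF, 0 °C to rt
Reagents that add atoms: chloromethyl methyl ether, COCCl
Why: Double Williamson-type O-alkylation of the bis-phenoxide with the hard electrophile MOMCl occurs on oxygen only and installs the two acetal groups that later direct lithiation to the carbon between them.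

**Step 2**
Reactants: 3 2,4,6-trihydroxybenzaldehyde
Product: 4 4-(allyloxy)-2,6-dihydroxybenzaldehyde
Conditions: allyl alcohol (1.0 equiv), PPh3 (1.05 equiv), DIAD (1.05 equiv), THF, 0 °C to rt
Reagents that add atoms: allyl alcohol, C=CCO
Why: Mitsunobu etherification consumes the most acidic and least hindered hydroxyl, the 4-OH para to the formyl group, while the two ortho hydroxyls are held back by hydrogen bonding to the carbonyl and by crowding, and the neutral medium avoids C-allylation of the phloroglucinol ring.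

**Step 3**
Reactants: 4 4-(allyloxy)-2,6-dihydroxybenzaldehyde
Product: 5 4-(allyloxy)-2,6-bis(benzyloxy)benzaldehyde
Conditions: BnBr (2.5 equiv), K2CO3 (3 equiv), DMF, 60 °C
Reagents that add atoms: benzyl bromide, BrCc1ccccc1
Why: Williamson benzylation in warm DMF overcomes the hydrogen bond of the ortho phenols, the aldehyde has no α-hydrogen, and the allyl ether is inert to carbonate.

**Step 4**
Reactants: 5 4-(allyloxy)-2,6-bis(benzyloxy)benzaldehyde
Product: 7 2-[4-(allyloxy)-2,6-bis(benzyloxy)phenyl]acetaldehyde, via methyl enol ether 6 (not isolated)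
Conditions: Ph3P(CH2OMe)Cl, NaN(SiMe3)2, THF, 0 °C to rt; then 2 M HCl, THF, 40 °C
Reagents that add atoms: (methoxymethyl)triphenylphosphonium chloride, COC[P+](c1ccccc1)(c1ccccc1)c1ccccc1.[Cl-]; water, O
Why: Wittig methoxymethylenation followed by acid hydrolysis of the electron-rich enol ether is the standard one-carbon homologation of an aryl aldehyde to an arylacetaldehyde, and allyl and benzyl aryl ethers do not respond to dilute acid.

**Step 5**
Reactants: 2 1-methoxy-3,5-bis(methoxymethoxy)benzene; 7 2-[4-(allyloxy)-2,6-bis(benzyloxy)phenyl]acetaldehyde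
Product: 9 (±)-2-[4-(allyloxy)-2,6-bis(benzyloxy)phenyl]-1-[4-methoxy-2,6-bis(methoxymethoxy)phenyl]ethan-1-ol, via aryllithium 8 (not isolated)
Conditions: 2 (1.3 equiv), n-BuLi (1.25 equiv), THF, 0 °C to rt; then 7, −78 °C; aq NH4Cl
Reagents that add atoms: none
Why: Directed ortho-metalation is steered by both OMOM groups to their shared position (para to OMe), and the aryllithium adds to the unhindered aldehyde at −78 °C faster than it enolises it; the carbinol centre forms as a racemate and is erased in step 6.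

**Step 6**
Reactants: 9 (±)-2-[4-(allyloxy)-2,6-bis(benzyloxy)phenyl]-1-[4-methoxy-2,6-bis(methoxymethoxy)phenyl]ethan-1-ol
Product: 10 2-[4-(allyloxy)-2,6-bis(benzyloxy)phenyl]-1-[4-methoxy-2,6-bis(methoxymethoxy)phenyl]ethan-1-one
Conditions: Dess–Martin periodinane (1.2 equiv), CH2Cl2, 0 °C to rt
Reagents that add atoms: none
Why: Dess–Martin oxidation converts the secondary benzylic alcohol into the ketone under near-neutral conditions that leave the MOM, benzyl and allyl ethers and the electron-rich rings untouched.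

**Step 7**
Reactants: 10 2-[4-(allyloxy)-2,6-bis(benzyloxy)phenyl]-1-[4-methoxy-2,6-bis(methoxymethoxy)phenyl]ethan-1-one
Product: 11 2-[4-(allyloxy)-2,6-bis(benzyloxy)phenyl]-1-(2,6-dihydroxy-4-methoxyphenyl)ethan-1-one
Conditions: conc. HCl (cat.), MeOH/THF, 45 °C
Reagents that add atoms: none
Why: Acid-catalysed acetal exchange with methanol removes both MOM groups, helped by the hydrogen bond each freed phenol forms to the ketone, whereas benzyl, allyl and methyl aryl ethers are stable to dilute HCl.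

**Step 8**
Reactants: 11 2-[4-(allyloxy)-2,6-bis(benzyloxy)phenyl]-1-(2,6-dihydroxy-4-methoxyphenyl)ethan-1-one
Product: 12 2-[4-(allyloxy)-2,6-bis(benzyloxy)phenyl]-1-[2-(benzyloxy)-6-hydroxy-4-methoxyphenyl]ethan-1-one
Conditions: BnBr (1.05 equiv), K2CO3 (1.2 equiv), acetone, reflux
Reagents that add atoms: benzyl bromide, BrCc1ccccc1
Why: Williamson monobenzylation of a 2,6-dihydroxyaryl ketone stops after one alkylation because the remaining hydroxyl is then locked in a strong hydrogen bond to the carbonyl and is a poor nucleophile under mild carbonate conditions.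

**Step 9**
Reactants: 12 2-[4-(allyloxy)-2,6-bis(benzyloxy)phenyl]-1-[2-(benzyloxy)-6-hydroxy-4-methoxyphenyl]ethan-1-one; 13 4-methoxybenzoyl chloride
Product: 17 3-[4-(allyloxy)-2,6-bis(benzyloxy)phenyl]-5-(benzyloxy)-7-methoxy-2-(4-methoxyphenyl)-4H-chromen-4-one, via aryl anisoate 14 (not isolated), via 1,3-diketone 15 (not isolated), via cyclic hemiketal 16 (not isolated)
Conditions: 13 (1.5 equiv), DBU (4 equiv), pyridine, 0 to 90 °C; aq HCl wash; then p-TsOH·H2O (20 mol %), toluene, 80 °C
Reagents that add atoms: none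
Why: DBU promotes O-aroylation of the hydrogen-bonded phenol of 12 to ester 14 and then deprotonates the CH2 group, which is acidified by the ketone on one side and the aryl ring on the other; the enolate carbon attacks the neighbouring ester carbonyl through a six-membered transition state, so the anisoyl group moves from oxygen to carbon and C2–C3 is formed (diketone 15). This is the Baker–Venkataraman rearrangement, and its use on 2-hydroxydeoxybenzoins followed by cyclodehydration is the classical entry to 2,3-diarylchromones. The released phenol adds to the anisoyl carbonyl in a 6-exo-trig closure that forms O1–C2 (hemiketal 16), and p-TsOH then removes water to give ring C as a pyran-4-one. No stereocentre is kept, since C2 and C3 of 16 both become sp2. The step needs C- rather than O-acylation of the enolate and only one acylation: the ortho ester tether lets only the carbon reach the carbonyl in a six-membered array, and C3 of 15 has no room for a second acyl group. The acyl-transfer equilibria are reversible but the loss of water is not, and because C3–C6'' is already present the crowding is met only in intramolecular events.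

**Step 10**
Reactants: 17 3-[4-(allyloxy)-2,6-bis(benzyloxy)phenyl]-5-(benzyloxy)-7-methoxy-2-(4-methoxyphenyl)-4H-chromen-4-one
Product: 18 5-(benzyloxy)-3-[2,6-bis(benzyloxy)-4-hydroxyphenyl]-7-methoxy-2-(4-methoxyphenyl)-4H-chromen-4-one
Conditions: Pd(PPh3)4 (5 mol %), morpholine (5 equiv), THF, rt
Reagents that add atoms: none
Why: In this Tsuji–Trost-type deallylation, zerovalent palladium ionises the aryl allyl ether to a π-allyl complex that morpholine intercepts, which frees only the phenol para to the biaryl bond (the future O1'') and touches neither the benzyl ethers nor the flavone.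

**Step 11**
Reactants: 18 5-(benzyloxy)-3-[2,6-bis(benzyloxy)-4-hydroxyphenyl]-7-methoxy-2-(4-methoxyphenyl)-4H-chromen-4-one
Product: 19 5-(benzyloxy)-3-[2,6-bis(benzyloxy)-4-hydroxy-3-iodophenyl]-7-methoxy-2-(4-methoxyphenyl)-4H-chromen-4-one
Conditions: NIS (1.0 equiv), CH2Cl2, −20 to 0 °C, dark
Reagents that add atoms: N-iodosuccinimide, O=C1CCC(=O)N1I
Why: Electrophilic aromatic iodination goes to the ring with one free hydroxyl, two benzyloxy donors and no acceptor, which is far more nucleophilic than carbonyl-bearing ring A or the anisyl ring, and its two open positions (both ortho to OH) are constitutionally equivalent, so one equivalent of NIS should give one regioisomer.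

**Step 12**
Reactants: 19 5-(benzyloxy)-3-[2,6-bis(benzyloxy)-4-hydroxy-3-iodophenyl]-7-methoxy-2-(4-methoxyphenyl)-4H-chromen-4-one
Product: 21 3-[3-acetyl-2,6-bis(benzyloxy)-4-hydroxyphenyl]-5-(benzyloxy)-7-methoxy-2-(4-methoxyphenyl)-4H-chromen-4-one, via ethyl enol ether 20 (not isolated)
Conditions: Bu3SnC(OEt)=CH2 (1.5 equiv), PdCl2(PPh3)2 (5 mol %), toluene, 100 °C; then 1 M HCl, THF, rt
Reagents that add atoms: tributyl(1-ethoxyvinyl)stannane, C=C(OCC)[Sn](CCCC)(CCCC)CCCC; water, O
Why: Stille coupling with the 1-ethoxyvinyl stannane as acetyl-anion equivalent replaces iodine by carbon without the Lewis acid that a Fries or Friedel–Crafts acetylation would need and the benzyl ethers would not tolerate, and dilute acid then hydrolyses the enol ether to the hydrogen-bonded methyl ketone.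

**Step 13**
Reactants: 21 3-[3-acetyl-2,6-bis(benzyloxy)-4-hydroxyphenyl]-5-(benzyloxy)-7-methoxy-2-(4-methoxyphenyl)-4H-chromen-4-one
Product: 23 5,7-bis(benzyloxy)-6-[5-(benzyloxy)-7-methoxy-2-(4-methoxyphenyl)-4-oxo-4H-chromen-3-yl]-4H-chromen-4-one, via enaminone 22 (not isolated)
Conditions: Me2NCH(OMe)2 (5 equiv), toluene, 95 °C; evaporate; then conc. HCl, CH2Cl2, rt
Reagents that add atoms: N,N-dimethylformamide dimethyl acetal, COC(OC)N(C)C
Why: Condensation of the methyl ketone with DMF dimethyl acetal gives the (E)-enaminone, and acid triggers conjugate addition of the ortho phenol and loss of dimethylamine (addition–elimination), the standard route to 2,3-unsubstituted chromones.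

**Step 14**
Reactants: 23 5,7-bis(benzyloxy)-6-[5-(benzyloxy)-7-methoxy-2-(4-methoxyphenyl)-4-oxo-4H-chromen-3-yl]-4H-chromen-4-one; 24 4-(benzyloxy)phenylboronic acid
Product: 25 (2R)-5,7-bis(benzyloxy)-2-[4-(benzyloxy)phenyl]-6-[5-(benzyloxy)-7-methoxy-2-(4-methoxyphenyl)-4-oxo-4H-chromen-3-yl]chroman-4-one
Conditions: [Rh(OH)(cod)]2 (3 mol %), (R)-MeO-F12-BIPHEP [(R)-2,2'-bis{bis(3,4,5-trifluorophenyl)phosphino}-6,6'-dimethoxybiphenyl] (6.6 mol %), 24 (3 equiv), toluene, H2O (5 equiv), 30 °C
Reagents that add atoms: none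
Why: In this Hayashi–Miyaura 1,4-addition the aryl-rhodium species formed by transmetalation inserts the only accessible enone, the unsubstituted C2''=C3'' bond (flavone C2=C3 is tetrasubstituted and inert), and the (R)-configured electron-poor bisphosphine directs the aryl group to the Si face of C2'' to set (R), a sense expected by analogy with the (S)-ligand/(S)-adduct pairing of this ligand family and to be checked by circular dichroism, with the antipodal ligand available should the check say otherwise.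

**Step 15**
Reactants: 25 (2R)-5,7-bis(benzyloxy)-2-[4-(benzyloxy)phenyl]-6-[5-(benzyloxy)-7-methoxy-2-(4-methoxyphenyl)-4-oxo-4H-chromen-3-yl]chroman-4-one
Product: 26 (2R)-5,7-dihydroxy-6-[5-hydroxy-7-methoxy-2-(4-methoxyphenyl)-4-oxo-4H-chromen-3-yl]-2-(4-hydroxyphenyl)chroman-4-one
Conditions: H2 (1 atm), 10% Pd/C, EtOAc/MeOH, rt; filtration and evaporation only
Reagents that add atoms: none
Why: Hydrogenolysis over Pd/C cleaves all four O-benzyl bonds under neutral conditions, so C2'' is not epimerised through ring opening to the chalcone, the two methyl ethers stay, and the tetrasubstituted flavone alkene and the chelated ketones are not reduced.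

**Compound list**
1 | 5-methoxyresorcinol | COc1cc(O)cc(O)c1 | starting material
2 | 1-methoxy-3,5-bis(methoxymethoxy)benzene | COCOc1cc(OC)cc(OCOC)c1 | intermediate
3 | 2,4,6-trihydroxybenzaldehyde | O=Cc1c(O)cc(O)cc1O | starting material
4 | 4-(allyloxy)-2,6-dihydroxybenzaldehyde | C=CCOc1cc(O)c(C=O)c(O)c1 | intermediate
5 | 4-(allyloxy)-2,6-bis(benzyloxy)benzaldehyde | C=CCOc1cc(OCc2ccccc2)c(C=O)c(OCc2ccccc2)c1 | intermediate
6 | 5-(allyloxy)-1,3-bis(benzyloxy)-2-(2-methoxyvinyl)benzene (E/Z mixture) | C=CCOc1cc(OCc2ccccc2)c(C=COC)c(OCc2ccccc2)c1 | intermediate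
7 | 2-[4-(allyloxy)-2,6-bis(benzyloxy)phenyl]acetaldehyde | C=CCOc1cc(OCc2ccccc2)c(CC=O)c(OCc2ccccc2)c1 | intermediate
8 | [4-methoxy-2,6-bis(methoxymethoxy)phenyl]lithium | COCOc1cc(OC)cc(OCOC)c1[Li] | intermediate
9 | (±)-2-[4-(allyloxy)-2,6-bis(benzyloxy)phenyl]-1-[4-methoxy-2,6-bis(methoxymethoxy)phenyl]ethan-1-ol | C=CCOc1cc(OCc2ccccc2)c(CC(O)c2c(OCOC)cc(OC)cc2OCOC)c(OCc2ccccc2)c1 | intermediate
10 | 2-[4-(allyloxy)-2,6-bis(benzyloxy)phenyl]-1-[4-methoxy-2,6-bis(methoxymethoxy)phenyl]ethan-1-one | C=CCOc1cc(OCc2ccccc2)c(CC(=O)c2c(OCOC)cc(OC)cc2OCOC)c(OCc2ccccc2)c1 | intermediate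
11 | 2-[4-(allyloxy)-2,6-bis(benzyloxy)phenyl]-1-(2,6-dihydroxy-4-methoxyphenyl)ethan-1-one | C=CCOc1cc(OCc2ccccc2)c(CC(=O)c2c(O)cc(OC)cc2O)c(OCc2ccccc2)c1 | intermediate
12 | 2-[4-(allyloxy)-2,6-bis(benzyloxy)phenyl]-1-[2-(benzyloxy)-6-hydroxy-4-methoxyphenyl]ethan-1-one | C=CCOc1cc(OCc2ccccc2)c(CC(=O)c2c(O)cc(OC)cc2OCc2ccccc2)c(OCc2ccccc2)c1 | intermediate
13 | 4-methoxybenzoyl chloride | COc1ccc(C(=O)Cl)cc1 | starting material
14 | 2-{[4-(allyloxy)-2,6-bis(benzyloxy)phenyl]acetyl}-3-(benzyloxy)-5-methoxyphenyl 4-methoxybenzoate | C=CCOc1cc(OCc2ccccc2)c(CC(=O)c2c(OC(=O)c3ccc(OC)cc3)cc(OC)cc2OCc2ccccc2)c(OCc2ccccc2)c1 | intermediate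
15 | 2-[4-(allyloxy)-2,6-bis(benzyloxy)phenyl]-1-[2-(benzyloxy)-6-hydroxy-4-methoxyphenyl]-3-(4-methoxyphenyl)propane-1,3-dione (racemic) | C=CCOc1cc(OCc2ccccc2)c(C(C(=O)c2ccc(OC)cc2)C(=O)c2c(O)cc(OC)cc2OCc2ccccc2)c(OCc2ccccc2)c1 | intermediate
16 | 3-[4-(allyloxy)-2,6-bis(benzyloxy)phenyl]-5-(benzyloxy)-2-hydroxy-7-methoxy-2-(4-methoxyphenyl)chroman-4-one (mixture of stereoisomers) | COc1ccc(C2(O)Oc3cc(OC)cc(OCc4ccccc4)c3C(=O)C2c2c(OCc3ccccc3)cc(OCC=C)cc2OCc2ccccc2)cc1 | intermediate
17 | 3-[4-(allyloxy)-2,6-bis(benzyloxy)phenyl]-5-(benzyloxy)-7-methoxy-2-(4-methoxyphenyl)-4H-chromen-4-one | COc1ccc(-c2oc3cc(OC)cc(OCc4ccccc4)c3c(=O)c2-c2c(OCc4ccccc4)cc(OCC=C)cc2OCc2ccccc2)cc1 | intermediate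
18 | 5-(benzyloxy)-3-[2,6-bis(benzyloxy)-4-hydroxyphenyl]-7-methoxy-2-(4-methoxyphenyl)-4H-chromen-4-one | COc1ccc(-c2oc3cc(OC)cc(OCc4ccccc4)c3c(=O)c2-c2c(OCc4ccccc4)cc(O)cc2OCc2ccccc2)cc1 | intermediate
19 | 5-(benzyloxy)-3-[2,6-bis(benzyloxy)-4-hydroxy-3-iodophenyl]-7-methoxy-2-(4-methoxyphenyl)-4H-chromen-4-one | COc1ccc(-c2oc3cc(OC)cc(OCc4ccccc4)c3c(=O)c2-c2c(OCc4ccccc4)cc(O)c(I)c2OCc2ccccc2)cc1 | intermediate
20 | 5-(benzyloxy)-3-[2,6-bis(benzyloxy)-3-(1-ethoxyvinyl)-4-hydroxyphenyl]-7-methoxy-2-(4-methoxyphenyl)-4H-chromen-4-one | COc1ccc(-c2oc3cc(OC)cc(OCc4ccccc4)c3c(=O)c2-c2c(OCc4ccccc4)cc(O)c(C(=C)OCC)c2OCc2ccccc2)cc1 | intermediate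
21 | 3-[3-acetyl-2,6-bis(benzyloxy)-4-hydroxyphenyl]-5-(benzyloxy)-7-methoxy-2-(4-methoxyphenyl)-4H-chromen-4-one | COc1ccc(-c2oc3cc(OC)cc(OCc4ccccc4)c3c(=O)c2-c2c(OCc4ccccc4)cc(O)c(C(C)=O)c2OCc2ccccc2)cc1 | intermediate
22 | 3-{2,6-bis(benzyloxy)-3-[(E)-3-(dimethylamino)acryloyl]-4-hydroxyphenyl}-5-(benzyloxy)-7-methoxy-2-(4-methoxyphenyl)-4H-chromen-4-one | COc1ccc(-c2oc3cc(OC)cc(OCc4ccccc4)c3c(=O)c2-c2c(OCc4ccccc4)cc(O)c(C(=O)/C=C/N(C)C)c2OCc2ccccc2)cc1 | intermediate
23 | 5,7-bis(benzyloxy)-6-[5-(benzyloxy)-7-methoxy-2-(4-methoxyphenyl)-4-oxo-4H-chromen-3-yl]-4H-chromen-4-one | COc1ccc(-c2oc3cc(OC)cc(OCc4ccccc4)c3c(=O)c2-c2c(OCc4ccccc4)cc3occc(=O)c3c2OCc2ccccc2)cc1 | intermediate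
24 | 4-(benzyloxy)phenylboronic acid | OB(O)c1ccc(OCc2ccccc2)cc1 | starting material
25 | (2R)-5,7-bis(benzyloxy)-2-[4-(benzyloxy)phenyl]-6-[5-(benzyloxy)-7-methoxy-2-(4-methoxyphenyl)-4-oxo-4H-chromen-3-yl]chroman-4-one | COc1ccc(-c2oc3cc(OC)cc(OCc4ccccc4)c3c(=O)c2-c2c(OCc4ccccc4)cc3c(c2OCc2ccccc2)C(=O)C[C@H](c2ccc(OCc4ccccc4)cc2)O3)cc1 | intermediate
26 | (2R)-5,7-dihydroxy-6-[5-hydroxy-7-methoxy-2-(4-methoxyphenyl)-4-oxo-4H-chromen-3-yl]-2-(4-hydroxyphenyl)chroman-4-one (CNP0292254.1) | COc1ccc(-c2oc3cc(OC)cc(O)c3c(=O)c2-c2c(O)cc3c(c2O)C(=O)C[C@H](c2ccc(O)cc2)O3)cc1 | target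

Total step count: 15.
Longest linear sequence: 14 steps (steps 2 to 15, from 3). Step 1 is a one-step side branch.

**Steps most likely to fail**

**1. Step 9.**
- What may go wrong: the acyl shift may stall at the ester stage because the enolate carbon carries a di-ortho-substituted ring. The crowded diketone may revert by retro-Claisen cleavage. Excess acid chloride may aroylate the enolate on oxygen.
- Fallback, from 12 back to 17: the same two bonds are formed at the aldehyde oxidation level. Compound 12 is condensed with commercial 4-methoxybenzaldehyde (piperidine, toluene, reflux). This is a Knoevenagel condensation followed by oxa-Michael closure. It gives racemic 3-[4-(allyloxy)-2,6-bis(benzyloxy)phenyl]-5-(benzyloxy)-7-methoxy-2-(4-methoxyphenyl)chroman-4-one F1. DDQ in dioxane at reflux then dehydrogenates it across C2–C3 to 17. No acyl migration or 1,3-diketone is involved.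

**2. Step 14.**
- What may go wrong: insertion into the electron-rich 5,7-dialkoxychromone may be slow. The electron-rich boronic acid may undergo competing protodeboronation. Reversible ring opening of the product may erode enantiopurity.
- Fallback, from 21 back to 25 (bypassing 23): Claisen–Schmidt condensation of 21 with commercial 4-(benzyloxy)benzaldehyde (KOH, EtOH/THF, rt) gives the (E)-2'-hydroxychalcone F2. NaOAc in refluxing EtOH closes it by oxa-Michael addition to the racemic tetrabenzyl flavanone F3. Preparative chromatography on a polysaccharide carbamate chiral phase then delivers 25. The unwanted (2S)-tetrabenzyl flavanone F4 is returned to F3 by base equilibration through F2 and resolved again.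

**3. Step 5.**
- What may go wrong: proton transfer from the acidic CH2 of the arylacetaldehyde to the basic, hindered aryllithium (enolisation), followed by aldol self-condensation, would compete with addition.
- Fallback, from 7 and 8 back to 10 (bypassing 9 and step 6): a non-basic organometallic and a higher oxidation level are used.
  - Pinnick oxidation of 7 (NaClO2, NaH2PO4, 2-methyl-2-butene, t-BuOH/H2O) gives [4-(allyloxy)-2,6-bis(benzyloxy)phenyl]acetic acid F5.
  - Oxalyl chloride with catalytic DMF converts it into [4-(allyloxy)-2,6-bis(benzyloxy)phenyl]acetyl chloride F6.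
  - Aryllithium 8 is transmetalated with ZnCl2 to [4-methoxy-2,6-bis(methoxymethoxy)phenyl]zinc chloride F7.
  - Negishi acylation of F6 with F7 under Pd(PPh3)4 catalysis in THF gives ketone 10 directly.

**Further compounds**
F1 | step 9 | 3-[4-(allyloxy)-2,6-bis(benzyloxy)phenyl]-5-(benzyloxy)-7-methoxy-2-(4-methoxyphenyl)chroman-4-one (racemic, cis/trans not defined) | COc1ccc(C2Oc3cc(OC)cc(OCc4ccccc4)c3C(=O)C2c2c(OCc3ccccc3)cc(OCC=C)cc2OCc2ccccc2)cc1
F2 | step 14 | 3-{2,6-bis(benzyloxy)-3-[(E)-3-(4-(benzyloxy)phenyl)acryloyl]-4-hydroxyphenyl}-5-(benzyloxy)-7-methoxy-2-(4-methoxyphenyl)-4H-chromen-4-one | COc1ccc(-c2oc3cc(OC)cc(OCc4ccccc4)c3c(=O)c2-c2c(OCc4ccccc4)cc(O)c(C(=O)/C=C/c3ccc(OCc4ccccc4)cc3)c2OCc2ccccc2)cc1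
F3 | step 14 | racemic 5,7-bis(benzyloxy)-2-[4-(benzyloxy)phenyl]-6-[5-(benzyloxy)-7-methoxy-2-(4-methoxyphenyl)-4-oxo-4H-chromen-3-yl]chroman-4-one | COc1ccc(-c2oc3cc(OC)cc(OCc4ccccc4)c3c(=O)c2-c2c(OCc4ccccc4)cc3c(c2OCc2ccccc2)C(=O)CC(c2ccc(OCc4ccccc4)cc2)O3)cc1
F4 | step 14 | (2S)-5,7-bis(benzyloxy)-2-[4-(benzyloxy)phenyl]-6-[5-(benzyloxy)-7-methoxy-2-(4-methoxyphenyl)-4-oxo-4H-chromen-3-yl]chroman-4-one | COc1ccc(-c2oc3cc(OC)cc(OCc4ccccc4)c3c(=O)c2-c2c(OCc4ccccc4)cc3c(c2OCc2ccccc2)C(=O)C[C@@H](c2ccc(OCc4ccccc4)cc2)O3)cc1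
F5 | step 5 | [4-(allyloxy)-2,6-bis(benzyloxy)phenyl]acetic acid | C=CCOc1cc(OCc2ccccc2)c(CC(=O)O)c(OCc2ccccc2)c1
F6 | step 5 | [4-(allyloxy)-2,6-bis(benzyloxy)phenyl]acetyl chloride | C=CCOc1cc(OCc2ccccc2)c(CC(=O)Cl)c(OCc2ccccc2)c1
F7 | step 5 | [4-methoxy-2,6-bis(methoxymethoxy)phenyl]zinc chloride | COCOc1cc(OC)cc(OCOC)c1[Zn]Cl
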